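**Hard ceiling.** Taking one partner for each target, a flask with [partner] at 18.0 mM cannot hold more target than 18.0 mM, and the eta run, with its large excess of starting material, reads 16.1 mM of target after 15.0 min, less than that charge.

| flask | starting material | partner | protic impurity | remark | time |
|---|---|---|---|---|---|
| zeta | 18 mM | 18 mM | 2 mM | run made earlier |  |
| eta | 62 mM | 18 mM | 2 mM | run made earlier |  |
| grey | 12 mM | 18.0 mM | 2.00 mM |  | 20 min |
| green | 20 mM | 18.0 mM | 2.00 mM |  | 20 min |
| ochre | 30 mM | 18.0 mM | 2.00 mM |  | 20 min |
| red | 50 mM | 18.0 mM | 2.00 mM |  | 20 min |

| run | time / min | target / % | starting material / % |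
|---|---|---|---|
| zeta | 2.00 | 0.9 | 45.8 |
| zeta | 5.00 | 15.9 | 18.3 |
| zeta | 10.0 | 40.7 | 3.9 |
| zeta | 15.0 | 54.5 | 0 |
| eta | 1.00 | 0.4 | 70.2 |
| eta | 2.50 | 2.1 | 45.3 |
| eta | 6.00 | 14.4 | 17.8 |
| eta | 15.0 | 26.0 | 2.1 |

(each reading ± 1 percentage point)

- the numbers in the tables scatter by 1 percentage point (one standard deviation)
- "hardly changes" means that all values lie within two and a half points (for a concentration: within two and a half percent of the largest)

- amount of target at the end, in percent of the starting material charged for grey, green, ochre, red, in this order
- the course of these numbers from the first flask to the last (falls, then rises / rises, then falls / hardly changes / falls all the way / rises all the way)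

**Eta ledger.** I open the books on the partner, the limiting reagent in eta: of 18 mM charged, the reading books 16.1 mM as target and leaves 1.88 mM unbooked after 15.0 min, so by this reading, with its scatter, eta has filled 89.6% of its partner. On the other side, 71.9% of the starting material charged in eta is by then neither starting material nor target, so its loss has run well past what the partner can take up.

**Carried ceiling.** For red I reckon 36.0%, the partner ceiling, which is [partner] charged over [starting material] charged, read as a percent of the starting material. For ochre the same ratio gives 60.0%, which is higher than in red, and green has 90.0%. Grey holds less starting material than partner, so its ceiling is its own charge. If red fills its ceiling as eta filled its own, I expect about 32.3% of target in red, and I expect the row to fall.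

**The forecast.** The forecast gives 62%, 59%, 48% and 31.5%, with the course falls all the way, and it calls red “capped by the partner”.

**The result.** Grey, green, ochre and red give 65.0%, 60.2%, 49.1% and 32.0%, so the course is falls all the way.

    partner → second intermediate (k = 0.00360 s⁻¹)
    starting material → open intermediate (k = 0.00500 s⁻¹)
    starting material + protic impurity → quenched substrate (k = 2.40 M⁻¹ s⁻¹)
    open intermediate + second intermediate → target (k = 0.190 M⁻¹ s⁻¹)
    target ⇌ isomer of the product (K = 0.240, k = 1.40 × 10⁻⁴ s⁻¹)

**Closing books.** Red's target is held to 32.0%, with a ceiling of 36.0%, mainly because its partner is consumed: with that consumption taken away, red reaches 85.0%. After 20.0 min, red's partner stands as 16.0 mM of target, 1.41 mM of isomer of the product, 0.353 mM of second intermediate and 0.239 mM of partner, together 18.0 mM. In ochre after 200 min, target and isomer of the product together reach 60.0%, about its ceiling of 60.0%, while open intermediate stands at 33.3%.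

The data are calculated on assumed constants, noise included.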